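A curve that has gone nearly flat tempts me to take its last reading for the end, just as a simple overall equation tempts me to expect that Sub goes on turning until the charge is used.

| flask | Sub | Prd | time |
|---|---|---|---|
| elm | 0.120 M |  |  |
| ash | 0.0480 M |  |  |
| birch | 0.120 M | 0.0360 M |  |
| cedar | 0.180 M |  |  |
| oak | 0.120 M |  | 230 min |

| elm run: time / min | elm run: [Prd] / M | ash run: time / min | ash run: [Prd] / M | birch run: time / min | birch run: [Prd] / M | cedar run: time / min | cedar run: [Prd] / M |
|---|---|---|---|---|---|---|---|
| 3.1 | 6 × 10⁻⁴ | 3.1 | 0 | 3.1 | 0.0413 | 3.1 | 0.0010 |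
| 7.0 | 0.0045 | 7.0 | 0.0016 | 7.0 | 0.0468 | 7.0 | 0.0065 |
| 16 | 0.0155 | 16 | 0.0053 | 16 | 0.0625 | 16 | 0.0230 |
| 35 | 0.0334 | 35 | 0.0117 | 35 | 0.0810 | 35 | 0.0531 |
| 78 | 0.0456 | 78 | 0.0175 | 78 | 0.0917 | 78 | 0.0698 |

(scatter of a reading: 4 × 10⁻⁴ M)

- Overall: Sub -> Prd.
- Constant volume, constant temperature.
- An order is taken over about fifteen percent of the charge, up and down.

1. order of the initial rate in [Sub], near the charge of the elm run, the rate being that where two percent of its Sub are Prd (one fixed amount of Prd, the same in the runs compared)
2. Prd in the oak run at 230 min, as a share of the Sub charged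

Those two temptations are my extremes for the oak flask, which has the charge of the elm flask. If the flask has stopped at the last elm reading, oak ends at 38.0 % of its charge; if Sub simply keeps turning into Prd, oak ends near 100 percent. To place it between them, I read the elm run late. Prd rises at 9.42 × 10⁻⁴ M min⁻¹ between 16 min and 35 min, then at 2.84 × 10⁻⁴ M min⁻¹ up to 78 min. Setting these mean rates at the midpoints of their intervals gives a fade time, the time in which the rate falls by a factor e, of 25.8 min. The elm rate at its last reading is then about 1.23 × 10⁻⁴ M min⁻¹, and rate times fade time leaves a tail of 0.00319 M. The 152 min from the time of that reading to the oak time hold 5.88 fade times, so I count the whole tail, and oak ends at about 40.7 %. That is a generous figure, since on a bending curve the long last interval has a mean rate above its midpoint rate. I commit to the span from 38.0 % to 40.7 %.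

The forecast gives an order of 0.65, range 0.4 to 1, and 42 % for oak, range 40 % to 47 %, reasoning that “the catalyst is dying, with a half-life near 20 min”. Its value lies above my span.

The flask gives an order of 0.67 and 38.4 % for oak, below the low end of the forecast's range.

    Sub → Int (0.02880 min⁻¹)
    Int → Prd (0.06180 min⁻¹)
    Sub + Prd → 2 Prd (0.2964 M⁻¹ min⁻¹)
    Sub → Z (0.05070 min⁻¹)

The oak flask stops short because Sub also turns into Z. In the oak flask, the two first-order steps taken by themselves give Sub a lifetime of 12.6 min, shorter than my fade time of 25.8 min, and the oak time holds 18.3 of these lifetimes. In the oak run without that step, Prd reaches >99.9 % of the Sub charged.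

The earlier runs and the new flask come from a simulation from invented constants; scatter was added.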